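## Retrosynthetic overview

1. The target is two trans-2,3-diaryl-2,3-dihydrobenzofurans. DHB 1 has ring A (benzo ring, formyl on C5) and ring C (4-hydroxyphenyl on C2). Its C3 carries ring B, the resorcinol ring that is the benzo ring of DHB 2, which has ring D (3,5-dihydroxyphenyl on C3) and ring E (4-hydroxyphenyl on C2).
2. Last disconnection: CHO ⇐ Weinreb amide ⇐ a 12-membered aryl ester (lactone) between the carbonyl carbon on C5 of ring A and one meta-oxygen of ring D. This temporary ring and the acid oxidation level are what shape the precursor.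
3. Key disconnection: O1–C2 and C3a–C3 of DHB 2, formed together by an intramolecular oxidative (3+2) annulation of ring B (hydroxyl oxygen plus ortho carbon) across the alkene of a resveratrol unit held by that ester. Enabling feature: the ring E phenol is conjugated through the alkene to the future C3 (a vinylogous phenol, so oxidation makes that carbon electrophilic), and in the target the carbon on C5 of ring A and a meta-oxygen of ring D lie on the same face of ring B, close enough for a one-carbon bridge.
4. DHB 1 (C2–C3 bond) is made earlier by an enantioselective dirhodium-carbene C–H insertion; the resveratrol unit comes from a Heck reaction; the two are joined by esterification.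
5. Ring order: ring A bought → furan ring of DHB 1 (step 3) → 12-membered lactone and furan ring of DHB 2 in one operation (step 10) → lactone opened (step 11). The two hydrogens removed in step 10 are returned when the ester carbon is reduced to the aldehyde (steps 11 and 12).

Key step: step 10

Assumption: Rh2(R-PTAD)4 is taken to be the catalyst antipode that gives the (3R) series in step 3; if the sense of induction is the opposite, its enantiomer Rh2(S-PTAD)4 is used.

## Route

Step 1
Reactants: 1 5-bromo-2-hydroxybenzonitrile; 2 4-methoxybenzyl chloride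
Product: 3 5-bromo-2-[(4-methoxyphenyl)methoxy]benzonitrile
Conditions: K2CO3, KI (cat.), DMF, 60 °C
Reagents that add atoms: none
Why: Williamson ether synthesis, in which the acidic cyanophenol is alkylated on oxygen by the reactive benzylic chloride; no stereocenter is formed.

Step 2
Reactants: 3 5-bromo-2-[(4-methoxyphenyl)methoxy]benzonitrile; 4 3,5-dimethoxyphenylmagnesium chloride
Product: 6 {5-bromo-2-[(4-methoxyphenyl)methoxy]phenyl}(3,5-dimethoxyphenyl)methanone hydrazone (E/Z mixture), via N-H ketimine 5 (not isolated)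
Conditions: 4 (1.5 equiv), THF, 0 → 50 °C; MeOH; then N2H4·H2O (10 equiv), AcOH (cat.), EtOH, 70 °C
Reagents that add atoms: hydrazine hydrate, NN.O
Why: Grignard addition to the nitrile (Moureu–Mignonac ketimine synthesis) stops at the N-magnesio ketimine, and its N–H form should exchange with hydrazine (transimination) far more readily than the hindered diaryl ketone would condense; no stereocenter is formed.

Step 3
Reactants: 6 {5-bromo-2-[(4-methoxyphenyl)methoxy]phenyl}(3,5-dimethoxyphenyl)methanone hydrazone
Product: 8 (2S,3R)-5-bromo-3-(3,5-dimethoxyphenyl)-2-(4-methoxyphenyl)-2,3-dihydro-1-benzofuran (2,3-cis), via diaryldiazomethane 7 (not isolated)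
Conditions: MnO2, CH2Cl2, 0 °C, filter; then Rh2(R-PTAD)4 (1 mol %), CH2Cl2, −20 °C → rt
Reagents that add atoms: none
Why: Hydrazone oxidation gives the donor/donor diazo compound, and the chiral dirhodium tetracarboxylate carbene inserts into the benzylic C–H bond next to the ether oxygen (intramolecular 1,5 C–H insertion, established for hydrazones of 2-benzyloxybenzophenones); C3 is set by the catalyst and C2 cis to it in the concerted insertion.

Step 4
Reactants: 8 (2S,3R)-5-bromo-3-(3,5-dimethoxyphenyl)-2-(4-methoxyphenyl)-2,3-dihydro-1-benzofuran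
Product: 9 5-[(2R,3R)-5-bromo-2-(4-hydroxyphenyl)-2,3-dihydro-1-benzofuran-3-yl]benzene-1,3-diol (2,3-trans)
Conditions: BBr3 (6 equiv), CH2Cl2, −78 °C → rt; then H2O
Reagents that add atoms: none
Why: Lewis-acid demethylation of the three aryl methyl ethers, during which the C2–O bond should ionise reversibly to the para-oxygen-stabilised benzylic cation so that C2 equilibrates to the favoured trans isomer while C3 stays untouched.

Step 5
Reactants: 9 5-[(2R,3R)-5-bromo-2-(4-hydroxyphenyl)-2,3-dihydro-1-benzofuran-3-yl]benzene-1,3-diol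
Product: 10 (2R,3R)-5-bromo-3-{3,5-bis[(tert-butyldimethylsilyl)oxy]phenyl}-2-{4-[(tert-butyldimethylsilyl)oxy]phenyl}-2,3-dihydro-1-benzofuran
Conditions: TBSCl, imidazole, DMF, rt
Reagents that add atoms: tert-butyldimethylsilyl chloride, CC(C)(C)[Si](C)(C)Cl
Why: Standard silylation of the three phenols, which masks them for the organolithium and esterification steps; no stereocenter is touched.

Step 6
Reactants: 10 (2R,3R)-5-bromo-3-{3,5-bis[(tert-butyldimethylsilyl)oxy]phenyl}-2-{4-[(tert-butyldimethylsilyl)oxy]phenyl}-2,3-dihydro-1-benzofuran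
Product: 12 (2R,3R)-3-{3,5-bis[(tert-butyldimethylsilyl)oxy]phenyl}-2-{4-[(tert-butyldimethylsilyl)oxy]phenyl}-2,3-dihydro-1-benzofuran-5-carboxylic acid, via aryllithium 11 (not isolated)
Conditions: n-BuLi, THF, −78 °C; CO2 (g); then 1 M HCl
Reagents that add atoms: carbon dioxide, O=C=O
Why: Bromine–lithium exchange followed by carboxylation of the aryllithium is fast at −78 °C, where aryl silyl ethers and the benzylic C2–H are left alone.

Step 7
Reactants: 13 5-iodobenzene-1,3-diol; 14 tert-butyldimethyl(4-vinylphenoxy)silane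
Product: 15 5-[(E)-2-{4-[(tert-butyldimethylsilyl)oxy]phenyl}ethenyl]benzene-1,3-diol (4'-O-silylated resveratrol)
Conditions: Pd(OAc)2 (2 mol %), P(o-tol)3, Et3N, MeCN, 80 °C
Reagents that add atoms: none
Why: Mizoroki–Heck reaction of the aryl iodide with the styrene, where syn insertion and syn β-hydride elimination at zerovalent palladium give the E-stilbene.

Step 8
Reactants: 12 (2R,3R)-3-{3,5-bis[(tert-butyldimethylsilyl)oxy]phenyl}-2-{4-[(tert-butyldimethylsilyl)oxy]phenyl}-2,3-dihydro-1-benzofuran-5-carboxylic acid; 15 5-[(E)-2-{4-[(tert-butyldimethylsilyl)oxy]phenyl}ethenyl]benzene-1,3-diol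
Product: 16 3-hydroxy-5-[(E)-2-{4-[(tert-butyldimethylsilyl)oxy]phenyl}ethenyl]phenyl ester of acid 12
Conditions: EDC·HCl, DMAP (cat.), 15 (3 equiv), CH2Cl2, 0 °C → rt
Reagents that add atoms: none
Why: Steglich esterification of a benzoic acid with a phenol; the two hydroxyls of 15 are equivalent and its excess should keep the reaction at monoacylation.

Step 9
Reactants: 16 3-hydroxy-5-[(E)-2-{4-[(tert-butyldimethylsilyl)oxy]phenyl}ethenyl]phenyl ester of acid 12
Product: 17 3-hydroxy-5-[(E)-2-(4-hydroxyphenyl)ethenyl]phenyl (2R,3R)-3-(3,5-dihydroxyphenyl)-2-(4-hydroxyphenyl)-2,3-dihydro-1-benzofuran-5-carboxylate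
Conditions: HF·pyridine, pyridine, THF, 0 °C → rt
Reagents that add atoms: none
Why: Fluoride cleavage of the four aryl silyl ethers under buffered, non-basic conditions, which should leave the aryl ester, the stilbene and the trans-dihydrobenzofuran intact.

Step 10
Reactants: 17 3-hydroxy-5-[(E)-2-(4-hydroxyphenyl)ethenyl]phenyl (2R,3R)-3-(3,5-dihydroxyphenyl)-2-(4-hydroxyphenyl)-2,3-dihydro-1-benzofuran-5-carboxylate
Product: 19 12-membered macrolactone in which the C5 carboxyl of DHB 1 is esterified to a meta-hydroxyl of ring D of the newly formed (2R,3R)-DHB 2, via p-quinone methide 18 (not isolated)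
Conditions: PhI(OAc)2 (1.05 equiv, slow addition), (CF3)2CHOH/CH2Cl2, 0.5 mM, −20 → 0 °C, dark
Reagents that add atoms: none
Why: Proposed new method: PhI(OAc)2 in hexafluoroisopropanol takes two electrons from the ring E phenol, the only phenol conjugated to an alkene and therefore the most easily oxidised of the five, and the resulting phenoxonium ion is electrophilic at the alkene carbon that bears ring D; the ring B carbon ortho to C3 of DHB 1 and para to a hydroxyl attacks there in a Friedel–Crafts manner, and the p-quinone methide 18 so formed is closed by the adjacent ring B hydroxyl in an oxa-1,6-addition. The closest known reaction type is the oxidative (3+2) coupling of a 4-hydroxystilbene with a resorcinol ring by which resveratrol is dimerised to the ε-viniferin skeleton with FeCl3, together with phenol–arene cross-coupling by trivalent-iodine reagents in fluorinated alcohols; new is the tethered, macrocyclising cross version. The carbon–carbon bond closes the 12-membered lactone ring in a 12-exo-trig mode and the carbon–oxygen bond closes the dihydrofuran ring in a 5-exo-trig mode. C3 of DHB 2 is set in the carbon–carbon bond formation by the (3R) centre of DHB 1 relayed through the ester bridge: allylic 1,3-strain keeps the C3–H bond of DHB 1 in the plane of ring B and ring A on one face, the bridge holds ring D on that same face, and the only dihydrofuran that can then close has the 3R configuration; C2 follows as trans to ring D because the oxa-addition is reversible through the quinone methide and the trans isomer is favoured both kinetically and thermodynamically. The step needs chemoselective oxidation (secured by the conjugated phenol), regioselection on ring B (tether reach plus para-hydroxyl activation pick the carbon next to DHB 1 and not the one between the two hydroxyls), carbon rather than oxygen attack (hydrogen-bonding, non-nucleophilic solvent) and ring closure rather than oligomerisation (0.5 mM, slow addition of the oxidant).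

Step 11
Reactants: 19 12-membered macrolactone
Product: 20 (2R,3R)-3-[(2R,3R)-3-(3,5-dihydroxyphenyl)-6-hydroxy-2-(4-hydroxyphenyl)-2,3-dihydro-1-benzofuran-4-yl]-2-(4-hydroxyphenyl)-N-methoxy-N-methyl-2,3-dihydro-1-benzofuran-5-carboxamide
Conditions: MeNHOMe·HCl, i-PrMgCl (excess), THF, −20 → 0 °C; then aq. NH4Cl
Reagents that add atoms: N,O-dimethylhydroxylamine hydrochloride, CNOC.Cl
Why: The strained aryl ester is an active ester with a phenoxide leaving group, so the magnesium amide of N,O-dimethylhydroxylamine should open it to the Weinreb amide (ester aminolysis) while the phenols only consume base; no stereocenter is touched.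

Step 12
Reactants: 20 Weinreb amide
Product: 21 (2R,3R)-3-[(2R,3R)-3-(3,5-dihydroxyphenyl)-6-hydroxy-2-(4-hydroxyphenyl)-2,3-dihydro-1-benzofuran-4-yl]-2-(4-hydroxyphenyl)-2,3-dihydro-1-benzofuran-5-carbaldehyde (CNP0318276.1)
Conditions: i-Bu2AlH (excess), THF, −78 °C; then Rochelle salt (aq.)
Reagents that add atoms: none
Why: Weinreb amide reduction, in which the chelated tetrahedral aluminium intermediate survives until work-up so that reduction stops at the aldehyde, while the aluminium phenoxides formed from the five phenols are inert.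

## Compound list

1 | 5-bromo-2-hydroxybenzonitrile | N#Cc1cc(Br)ccc1O | starting material
2 | 4-methoxybenzyl chloride | COc1ccc(CCl)cc1 | starting material
3 | 5-bromo-2-[(4-methoxyphenyl)methoxy]benzonitrile | N#Cc1cc(Br)ccc1OCc1ccc(OC)cc1 | intermediate
4 | 3,5-dimethoxyphenylmagnesium chloride | COc1cc(OC)cc([Mg]Cl)c1 | starting material
5 | 1-{5-bromo-2-[(4-methoxyphenyl)methoxy]phenyl}-1-(3,5-dimethoxyphenyl)methanimine (N-H ketimine, not isolated) | N=C(c1cc(OC)cc(OC)c1)c1cc(Br)ccc1OCc1ccc(OC)cc1 | intermediate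
6 | {5-bromo-2-[(4-methoxyphenyl)methoxy]phenyl}(3,5-dimethoxyphenyl)methanone hydrazone | NN=C(c1cc(OC)cc(OC)c1)c1cc(Br)ccc1OCc1ccc(OC)cc1 | intermediate
7 | 4-bromo-2-[diazo(3,5-dimethoxyphenyl)methyl]-1-[(4-methoxyphenyl)methoxy]benzene (not isolated) | [N-]=[N+]=C(c1cc(OC)cc(OC)c1)c1cc(Br)ccc1OCc1ccc(OC)cc1 | intermediate
8 | (2S,3R)-5-bromo-3-(3,5-dimethoxyphenyl)-2-(4-methoxyphenyl)-2,3-dihydro-1-benzofuran (cis) | Brc1ccc2c(c1)[C@@H](c1cc(OC)cc(OC)c1)[C@@H](c1ccc(OC)cc1)O2 | intermediate
9 | 5-[(2R,3R)-5-bromo-2-(4-hydroxyphenyl)-2,3-dihydro-1-benzofuran-3-yl]benzene-1,3-diol (trans) | Brc1ccc2c(c1)[C@@H](c1cc(O)cc(O)c1)[C@H](c1ccc(O)cc1)O2 | intermediate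
10 | (2R,3R)-5-bromo-3-{3,5-bis[(tert-butyldimethylsilyl)oxy]phenyl}-2-{4-[(tert-butyldimethylsilyl)oxy]phenyl}-2,3-dihydro-1-benzofuran | Brc1ccc2c(c1)[C@@H](c1cc(O[Si](C)(C)C(C)(C)C)cc(O[Si](C)(C)C(C)(C)C)c1)[C@H](c1ccc(O[Si](C)(C)C(C)(C)C)cc1)O2 | intermediate
11 | 5-lithio analogue of 10 (aryllithium, not isolated) | [Li]c1ccc2c(c1)[C@@H](c1cc(O[Si](C)(C)C(C)(C)C)cc(O[Si](C)(C)C(C)(C)C)c1)[C@H](c1ccc(O[Si](C)(C)C(C)(C)C)cc1)O2 | intermediate
12 | (2R,3R)-3-{3,5-bis[(tert-butyldimethylsilyl)oxy]phenyl}-2-{4-[(tert-butyldimethylsilyl)oxy]phenyl}-2,3-dihydro-1-benzofuran-5-carboxylic acid | OC(=O)c1ccc2c(c1)[C@@H](c1cc(O[Si](C)(C)C(C)(C)C)cc(O[Si](C)(C)C(C)(C)C)c1)[C@H](c1ccc(O[Si](C)(C)C(C)(C)C)cc1)O2 | intermediate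
13 | 5-iodobenzene-1,3-diol | Oc1cc(O)cc(I)c1 | starting material
14 | tert-butyldimethyl(4-vinylphenoxy)silane | C=Cc1ccc(O[Si](C)(C)C(C)(C)C)cc1 | starting material
15 | 5-[(E)-2-{4-[(tert-butyldimethylsilyl)oxy]phenyl}ethenyl]benzene-1,3-diol | Oc1cc(O)cc(/C=C/c2ccc(O[Si](C)(C)C(C)(C)C)cc2)c1 | intermediate
16 | 3-hydroxy-5-[(E)-2-{4-[(tert-butyldimethylsilyl)oxy]phenyl}ethenyl]phenyl (2R,3R)-3-{3,5-bis[(tert-butyldimethylsilyl)oxy]phenyl}-2-{4-[(tert-butyldimethylsilyl)oxy]phenyl}-2,3-dihydro-1-benzofuran-5-carboxylate | CC(C)(C)[Si](C)(C)Oc1ccc(/C=C/c2cc(O)cc(OC(=O)c3ccc4c(c3)[C@@H](c3cc(O[Si](C)(C)C(C)(C)C)cc(O[Si](C)(C)C(C)(C)C)c3)[C@H](c3ccc(O[Si](C)(C)C(C)(C)C)cc3)O4)c2)cc1 | intermediate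
17 | 3-hydroxy-5-[(E)-2-(4-hydroxyphenyl)ethenyl]phenyl (2R,3R)-3-(3,5-dihydroxyphenyl)-2-(4-hydroxyphenyl)-2,3-dihydro-1-benzofuran-5-carboxylate | O=C(Oc1cc(O)cc(/C=C/c2ccc(O)cc2)c1)c1ccc2c(c1)[C@@H](c1cc(O)cc(O)c1)[C@H](c1ccc(O)cc1)O2 | intermediate
18 | p-quinone methide (not isolated): 12-membered lactone already closed by the new bond from ring B to the (R)-configured carbon bearing ring D, which carries a (4-oxocyclohexa-2,5-dien-1-ylidene)methyl group; both ring B hydroxyls free | O=C4c1ccc2c(c1)[C@@H](c1cc(O)cc(O)c1[C@@H](c1cc(O4)cc(O)c1)C=C1C=CC(=O)C=C1)[C@H](c1ccc(O)cc1)O2 | intermediate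
19 | 12-membered macrolactone: target skeleton with all four centres R, in which the ring A C5 carbon is a carboxyl esterified to one meta-oxygen of ring D | O=C4c1ccc2c(c1)[C@@H](c1cc(O)cc3c1[C@@H](c1cc(O4)cc(O)c1)[C@H](c1ccc(O)cc1)O3)[C@H](c1ccc(O)cc1)O2 | intermediate
20 | (2R,3R)-3-[(2R,3R)-3-(3,5-dihydroxyphenyl)-6-hydroxy-2-(4-hydroxyphenyl)-2,3-dihydro-1-benzofuran-4-yl]-2-(4-hydroxyphenyl)-N-methoxy-N-methyl-2,3-dihydro-1-benzofuran-5-carboxamide | CON(C)C(=O)c1ccc2c(c1)[C@@H](c1cc(O)cc3c1[C@@H](c1cc(O)cc(O)c1)[C@H](c1ccc(O)cc1)O3)[C@H](c1ccc(O)cc1)O2 | intermediate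
21 | (2R,3R)-3-[(2R,3R)-3-(3,5-dihydroxyphenyl)-6-hydroxy-2-(4-hydroxyphenyl)-2,3-dihydro-1-benzofuran-4-yl]-2-(4-hydroxyphenyl)-2,3-dihydro-1-benzofuran-5-carbaldehyde | O=Cc1ccc2c(c1)[C@@H](c1cc(O)cc3c1[C@@H](c1cc(O)cc(O)c1)[C@H](c1ccc(O)cc1)O3)[C@H](c1ccc(O)cc1)O2 | target

## Step count and risks

Total steps: 12. Longest linear sequence: 11 (steps 1–6 and 8–12; step 7 is the side branch).

Steps most likely to fail:

1. Step 10 (proposed new method). What may go wrong: the strained 12-membered transition state is not reached, so that oligomerisation, oxygen attack on the cation or over-oxidation of the other phenols takes over. The fallback uses known chemistry without the tether; it sets out from acid 12 and comes back at Weinreb amide 20. Acid 12 is condensed with N,O-dimethylhydroxylamine hydrochloride (EDC·HCl, i-Pr2NEt) to the tris-silylated Weinreb amide F1, which HF·pyridine desilylates to the triphenolic Weinreb amide F2. Separately, diol 15 is acetylated (Ac2O, pyridine) to 3,5-di-O-acetyl-4'-O-silylresveratrol F3 and desilylated (HF·pyridine) to 3,5-di-O-acetylresveratrol F4, whose only free phenol is the conjugated one and whose ring D can no longer act as a nucleophile. F2 and F4 are coupled intermolecularly with FeCl3·6H2O in acetone, the oxidative resorcinol–hydroxystilbene (3+2) coupling known from the dimerisation of resveratrol, to give the diacetate F5. A mixture with the diastereomer at the two new centres is to be expected and would be separated by chromatography. K2CO3 in MeOH at 0 °C then removes the two acetates and returns to 20.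

2. Step 3. What may go wrong: insufficient enantiofacial control by the chiral catalyst on this substrate. The fallback sets out from hydrazone 6 and comes back at 8. Oxidation as before and insertion with achiral Rh2(OAc)4 should give the racemic cis-dihydrobenzofuran, that is 8 together with its (2R,3S) enantiomer F6. The racemate is resolved by preparative chromatography on a chiral stationary phase (amylose tris(3,5-dimethylphenylcarbamate), supercritical CO2/MeOH), and the (2S,3R) enantiomer is carried on as 8.

3. Step 11. What may go wrong: precipitation of the magnesium polyphenoxide, acyl transfer to phenoxides, or base-induced opening of the dihydrofurans through quinone methides in competition with aminolysis. The fallback sets out from macrolactone 19 and comes back at the target 21 without passing through 20. LiAlH4 (THF, 0 °C) opens the lactone reductively to the benzylic alcohol F7 (hydroxymethyl in place of formyl), and activated MnO2 in acetone oxidises this para-alkoxybenzylic alcohol to the aldehyde 21.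

Further compounds
F1 | step 10 | (2R,3R)-3-{3,5-bis[(tert-butyldimethylsilyl)oxy]phenyl}-2-{4-[(tert-butyldimethylsilyl)oxy]phenyl}-N-methoxy-N-methyl-2,3-dihydro-1-benzofuran-5-carboxamide | CON(C)C(=O)c1ccc2c(c1)[C@@H](c1cc(O[Si](C)(C)C(C)(C)C)cc(O[Si](C)(C)C(C)(C)C)c1)[C@H](c1ccc(O[Si](C)(C)C(C)(C)C)cc1)O2
F2 | step 10 | (2R,3R)-3-(3,5-dihydroxyphenyl)-2-(4-hydroxyphenyl)-N-methoxy-N-methyl-2,3-dihydro-1-benzofuran-5-carboxamide | CON(C)C(=O)c1ccc2c(c1)[C@@H](c1cc(O)cc(O)c1)[C@H](c1ccc(O)cc1)O2
F3 | step 10 | 5-[(E)-2-{4-[(tert-butyldimethylsilyl)oxy]phenyl}ethenyl]-1,3-phenylene diacetate | CC(=O)Oc1cc(OC(C)=O)cc(/C=C/c2ccc(O[Si](C)(C)C(C)(C)C)cc2)c1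
F4 | step 10 | 5-[(E)-2-(4-hydroxyphenyl)ethenyl]-1,3-phenylene diacetate (3,5-di-O-acetylresveratrol) | CC(=O)Oc1cc(OC(C)=O)cc(/C=C/c2ccc(O)cc2)c1
F5 | step 10 | diacetate of 20 on the two ring D hydroxyls | CON(C)C(=O)c1ccc2c(c1)[C@@H](c1cc(O)cc3c1[C@@H](c1cc(OC(C)=O)cc(OC(C)=O)c1)[C@H](c1ccc(O)cc1)O3)[C@H](c1ccc(O)cc1)O2
F6 | step 3 | (2R,3S)-5-bromo-3-(3,5-dimethoxyphenyl)-2-(4-methoxyphenyl)-2,3-dihydro-1-benzofuran (enantiomer of 8) | Brc1ccc2c(c1)[C@H](c1cc(OC)cc(OC)c1)[C@H](c1ccc(OC)cc1)O2
F7 | step 11 | 5-(hydroxymethyl) analogue of 21 (benzylic alcohol, all four centres R) | OCc1ccc2c(c1)[C@@H](c1cc(O)cc3c1[C@@H](c1cc(O)cc(O)c1)[C@H](c1ccc(O)cc1)O3)[C@H](c1ccc(O)cc1)O2
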